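**Plan**

- Retrosynthesis cuts the ring A–C7 bond (aryl Grignard reagent + Weinreb amide), then the C8–C9 bond (enolate hydroxymethylation), then the ring B O–CH2 bond of an aryloxyacetic acid, and takes the masked hydroxyacetyl side chain of ring B back to acetosyringone.
- The enabling feature: C8 carries the ring B aryloxy oxygen, C9 and C7, so it is the α-carbon of an aryloxyacetic acid that lacks only the one-carbon oxygenated branch C9.
- Forward: acetosyringone → masked ring B phenol → aryloxyacetyl imide → C9 added at C8 → ring A joined at the acyl carbon (C7 ketone) → reduction → deprotection. Both arenes are bought; no ring of the target is built.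
- Stereochemistry: C8 (S) comes from (R)-4-benzyl-2-oxazolidinone in the enolate alkylation; C7 (R) comes from C8 through a chelation-controlled Zn(BH4)2 reduction to the erythro alcohol.

Key step: step 8

Remark: the target is read as (7R,8S) (erythro), with C7 the carbinol carbon, C8 the aryloxy carbon and C9 the hydroxymethyl carbon; "ArB" below means 4-{2-[(benzyloxy)methyl]-1,3-dioxolan-2-yl}-2,6-dimethoxyphenyl (masked ring B).

**Route**

Step 1
Reactants: 1 acetosyringone (4'-hydroxy-3',5'-dimethoxyacetophenone)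
Product: 2 1-[4-(allyloxy)-3,5-dimethoxyphenyl]ethan-1-one
Conditions: allyl bromide, K2CO3, DMF, 50 °C
Reagents that add atoms: allyl bromide, C=CCBr
Why: Williamson ether synthesis on the phenoxide, which caps the oxidation-prone 2,6-dimethoxyphenol with a group that can later be removed without touching benzyl ethers.

Step 2
Reactants: 2 1-[4-(allyloxy)-3,5-dimethoxyphenyl]ethan-1-one
Product: 3 2-[4-(allyloxy)-3,5-dimethoxyphenyl]-2,2-dimethoxyethan-1-ol
Conditions: PhI(OAc)2, KOH, MeOH, 0 °C → rt
Reagents that add atoms: methanol, CO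
Why: Moriarty oxidation with trivalent iodine in basic methanol, which should convert the aryl methyl ketone in one operation into the α-hydroxy dimethyl ketal and is known to tolerate isolated alkenes.

Step 3
Reactants: 3 2-[4-(allyloxy)-3,5-dimethoxyphenyl]-2,2-dimethoxyethan-1-ol
Product: 4 2-(allyloxy)-5-[2-(benzyloxy)-1,1-dimethoxyethyl]-1,3-dimethoxybenzene
Conditions: NaH, BnBr, Bu4NI (cat.), THF, 0 °C → rt
Reagents that add atoms: benzyl bromide, BrCc1ccccc1
Why: Williamson benzylation of the primary alkoxide under basic conditions, which the dimethyl ketal and the allyl ether should survive.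

Step 4
Reactants: 4 2-(allyloxy)-5-[2-(benzyloxy)-1,1-dimethoxyethyl]-1,3-dimethoxybenzene
Product: 5 2-[4-(allyloxy)-3,5-dimethoxyphenyl]-2-[(benzyloxy)methyl]-1,3-dioxolane
Conditions: HOCH2CH2OH, PPTS (cat.), toluene, 90 °C, 5 Å MS (MeOH removed)
Reagents that add atoms: ethylene glycol, OCCO
Why: Acid-catalysed transketalisation driven by removal of methanol, which should exchange the labile dimethyl ketal for the dioxolane that has to withstand the carboxylic acid, aluminium and zinc reagents ahead.

Step 5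
Reactants: 5 2-[4-(allyloxy)-3,5-dimethoxyphenyl]-2-[(benzyloxy)methyl]-1,3-dioxolane
Product: 6 4-{2-[(benzyloxy)methyl]-1,3-dioxolan-2-yl}-2,6-dimethoxyphenol (ArB–OH)
Conditions: Pd(PPh3)4 (cat.), morpholine, THF, rt
Reagents that add atoms: none
Why: Tsuji–Trost deallylation, in which zerovalent palladium ionises the allyl aryl ether to a π-allyl complex that morpholine captures, so the phenol should be freed with the benzyl ether and ketal intact.

Step 6
Reactants: 6 4-{2-[(benzyloxy)methyl]-1,3-dioxolan-2-yl}-2,6-dimethoxyphenol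
Product: 7 2-(ArB-oxy)acetic acid, i.e. 2-(4-{2-[(benzyloxy)methyl]-1,3-dioxolan-2-yl}-2,6-dimethoxyphenoxy)acetic acid
Conditions: NaH, BrCH2CO2H, THF–DMF, 0 → 60 °C; cold dilute HCl to pH 4
Reagents that add atoms: bromoacetic acid, OC(=O)CBr
Why: Williamson etherification of the sodium phenoxide with sodium bromoacetate, the standard one-step entry to aryloxyacetic acids, which places the hindered ring B ether on a primary carbon so that no displacement at the future stereocentre is needed.

Step 7
Reactants: 7 2-(ArB-oxy)acetic acid; 8 (R)-4-benzyl-2-oxazolidinone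
Product: 10 (R)-4-benzyl-3-[2-(ArB-oxy)acetyl]oxazolidin-2-one, via mixed pivalic anhydride 9 (not isolated)
Conditions: PivCl, Et3N, THF, −20 °C; then LiCl, 8, −20 °C → rt
Reagents that add atoms: none
Why: Mixed-anhydride N-acylation of the oxazolidinone, in which the lithium-activated carbamate nitrogen should attack the unhindered aryloxyacetyl carbonyl in preference to the pivaloyl carbonyl.

Step 8
Reactants: 10 (R)-4-benzyl-3-[2-(ArB-oxy)acetyl]oxazolidin-2-one; 11 benzyl chloromethyl ether (freshly distilled)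
Product: 13 (R)-4-benzyl-3-[(S)-3-(benzyloxy)-2-(ArB-oxy)propanoyl]oxazolidin-2-one, via sodium Z-enolate 12 (not isolated)
Conditions: NaN(SiMe3)2, THF, −78 °C; then 11, −78 → −45 °C; aq NH4Cl
Reagents that add atoms: none
Why: NaN(SiMe3)2 removes one C8 proton of 10 to give the sodium Z-enolate 12, in which sodium bridges the enolate oxygen and the oxazolidinone carbonyl and the aryloxy group sits cis to the enolate oxygen; C8 then displaces chloride from 11 in an SN2-type alkylation that forms the C8–C9 bond. The closest known reaction type is the Evans alkylation of N-acyloxazolidinone enolates in its glycolate variant, with benzyl chloromethyl ether as the formaldehyde equivalent. No ring is closed. The one new stereocentre, C8, is controlled by the C4 benzyl group of the (R)-auxiliary, which shields one face of the rigid chelate so that the electrophile should add to the Si face of C8 and give the S configuration. The step needs facial selectivity and C- rather than O-alkylation at temperatures where a glycolate enolate is still intact; the chelated Z geometry and the high reactivity of the α-chloro ether should secure both. The product is quenched cold, so the remaining C8–H should not be exchanged.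

Step 9
Reactants: 13 (R)-4-benzyl-3-[(S)-3-(benzyloxy)-2-(ArB-oxy)propanoyl]oxazolidin-2-one
Product: 14 (S)-3-(benzyloxy)-2-(ArB-oxy)-N-methoxy-N-methylpropanamide
Conditions: MeONHMe·HCl, AlMe3, CH2Cl2, 0 °C; then 13, −10 °C → rt; aq potassium sodium tartrate
Reagents that add atoms: N,O-dimethylhydroxylamine hydrochloride, CNOC.Cl
Why: Weinreb transamination with the aluminium amide, which should attack the exocyclic carbonyl (activated by the α-aryloxy group), release the auxiliary for recovery and, being non-basic, leave C8 untouched.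

Step 10
Reactants: 15 4-bromo-2-methoxyphenol
Product: 16 1-(benzyloxy)-4-bromo-2-methoxybenzene
Conditions: BnBr, K2CO3, DMF, rt
Reagents that add atoms: benzyl bromide, BrCc1ccccc1
Why: Williamson benzylation of the ring A phenol, so that all three benzyl ethers can be removed together at the end.

Step 11
Reactants: 14 (S)-3-(benzyloxy)-2-(ArB-oxy)-N-methoxy-N-methylpropanamide; 16 1-(benzyloxy)-4-bromo-2-methoxybenzene
Product: 19 (S)-3-(benzyloxy)-1-[4-(benzyloxy)-3-methoxyphenyl]-2-(ArB-oxy)propan-1-one, via arylmagnesium bromide 17 (not isolated), via bromomagnesium hemiaminal chelate 18 (not isolated)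
Conditions: 16, Mg (I2 crystal), THF, rt → 40 °C; then 14, THF, −20 → 0 °C; cold aq NH4Cl
Reagents that add atoms: none
Why: Weinreb ketone synthesis, in which the aryl Grignard reagent adds once to give the stable five-membered magnesium chelate 18 that releases the ketone only on cold, nearly neutral quench, which should keep the base-sensitive C8 centre intact and prevent over-addition.

Step 12
Reactants: 19 (S)-3-(benzyloxy)-1-[4-(benzyloxy)-3-methoxyphenyl]-2-(ArB-oxy)propan-1-one
Product: 20 (1R,2S)-3-(benzyloxy)-1-[4-(benzyloxy)-3-methoxyphenyl]-2-(ArB-oxy)propan-1-ol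
Conditions: Zn(BH4)2, Et2O–CH2Cl2, −30 → 0 °C; H2O
Reagents that add atoms: none
Why: Cram-chelate controlled reduction, in which divalent zinc bridges the C7 carbonyl oxygen and the C8 aryloxy oxygen (assisted by an ortho methoxy group of ring B) so that hydride should reach C7 from the face bearing H8, away from the C9 benzyloxymethyl group, setting C7 as R (erythro, anti).

Step 13
Reactants: 20 (1R,2S)-3-(benzyloxy)-1-[4-(benzyloxy)-3-methoxyphenyl]-2-(ArB-oxy)propan-1-ol
Product: 21 (1R,2S)-1-(4-hydroxy-3-methoxyphenyl)-2-{4-[2-(hydroxymethyl)-1,3-dioxolan-2-yl]-2,6-dimethoxyphenoxy}propane-1,3-diol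
Conditions: H2 (1 atm), Pd/C (10 wt% Pd), EtOAc–EtOH, rt
Reagents that add atoms: none
Why: Catalytic hydrogenolysis of the one aryl and two alkyl benzyl ethers under neutral conditions, where the secondary benzylic C7–OH and the fully substituted aryl ketal are expected to be much slower to cleave; the ring B ketone is still masked and cannot be reduced.

Step 14
Reactants: 21 (1R,2S)-1-(4-hydroxy-3-methoxyphenyl)-2-{4-[2-(hydroxymethyl)-1,3-dioxolan-2-yl]-2,6-dimethoxyphenoxy}propane-1,3-diol
Product: 22 2-hydroxy-1-(4-{[(1R,2S)-1,3-dihydroxy-1-(4-hydroxy-3-methoxyphenyl)propan-2-yl]oxy}-3,5-dimethoxyphenyl)ethan-1-one (target)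
Conditions: 0.5 M aq HCl, THF, rt (monitored); NaHCO3
Reagents that add atoms: water, O
Why: Specific-acid-catalysed ketal hydrolysis, in which the dioxolane carbon should ionise to an aryl-stabilised oxocarbenium ion far faster than the C7 carbinol (whose ionisation is retarded by the adjacent aryloxy and hydroxymethyl groups), releasing the hydroxyacetyl ketone without disturbing C7 or C8.

**Compound list**

1 | acetosyringone | CC(=O)c1cc(OC)c(O)c(OC)c1 | starting material
2 | 1-[4-(allyloxy)-3,5-dimethoxyphenyl]ethan-1-one | CC(=O)c1cc(OC)c(OCC=C)c(OC)c1 | intermediate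
3 | 2-[4-(allyloxy)-3,5-dimethoxyphenyl]-2,2-dimethoxyethan-1-ol | OCC(OC)(OC)c1cc(OC)c(OCC=C)c(OC)c1 | intermediate
4 | 2-(allyloxy)-5-[2-(benzyloxy)-1,1-dimethoxyethyl]-1,3-dimethoxybenzene | COC(COCc1ccccc1)(OC)c1cc(OC)c(OCC=C)c(OC)c1 | intermediate
5 | 2-[4-(allyloxy)-3,5-dimethoxyphenyl]-2-[(benzyloxy)methyl]-1,3-dioxolane | C=CCOc1c(OC)cc(C2(COCc3ccccc3)OCCO2)cc1OC | intermediate
6 | 4-{2-[(benzyloxy)methyl]-1,3-dioxolan-2-yl}-2,6-dimethoxyphenol | COc1cc(C2(COCc3ccccc3)OCCO2)cc(OC)c1O | intermediate
7 | 2-(4-{2-[(benzyloxy)methyl]-1,3-dioxolan-2-yl}-2,6-dimethoxyphenoxy)acetic acid | OC(=O)COc1c(OC)cc(C2(COCc3ccccc3)OCCO2)cc1OC | intermediate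
8 | (R)-4-benzyl-2-oxazolidinone | O=C1N[C@H](Cc2ccccc2)CO1 | starting material
9 | mixed pivalic anhydride of 7 (not isolated) | CC(C)(C)C(=O)OC(=O)COc1c(OC)cc(C2(COCc3ccccc3)OCCO2)cc1OC | intermediate
10 | (R)-4-benzyl-3-[2-(4-{2-[(benzyloxy)methyl]-1,3-dioxolan-2-yl}-2,6-dimethoxyphenoxy)acetyl]oxazolidin-2-one | O=C(COc1c(OC)cc(C2(COCc3ccccc3)OCCO2)cc1OC)N1[C@H](Cc2ccccc2)COC1=O | intermediate
11 | benzyl chloromethyl ether | ClCOCc1ccccc1 | starting material
12 | sodium Z-enolate of 10 (not isolated) | [Na+].[O-]/C(=C\Oc1c(OC)cc(C2(COCc3ccccc3)OCCO2)cc1OC)N1[C@H](Cc2ccccc2)COC1=O | intermediate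
13 | (R)-4-benzyl-3-[(S)-3-(benzyloxy)-2-(4-{2-[(benzyloxy)methyl]-1,3-dioxolan-2-yl}-2,6-dimethoxyphenoxy)propanoyl]oxazolidin-2-one | O=C([C@H](COCc1ccccc1)Oc1c(OC)cc(C2(COCc3ccccc3)OCCO2)cc1OC)N1[C@H](Cc2ccccc2)COC1=O | intermediate
14 | (S)-3-(benzyloxy)-2-(4-{2-[(benzyloxy)methyl]-1,3-dioxolan-2-yl}-2,6-dimethoxyphenoxy)-N-methoxy-N-methylpropanamide | CON(C)C(=O)[C@H](COCc1ccccc1)Oc1c(OC)cc(C2(COCc3ccccc3)OCCO2)cc1OC | intermediate
15 | 4-bromo-2-methoxyphenol | COc1cc(Br)ccc1O | starting material
16 | 1-(benzyloxy)-4-bromo-2-methoxybenzene | COc1cc(Br)ccc1OCc1ccccc1 | intermediate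
17 | [4-(benzyloxy)-3-methoxyphenyl]magnesium bromide (not isolated) | COc1cc([Mg]Br)ccc1OCc1ccccc1 | intermediate
18 | bromomagnesium alkoxide of the N-methoxy-N-methyl hemiaminal from 14 and 17 (not isolated; C8 S, hemiaminal carbon undefined) | COc1cc(C(O[Mg]Br)(N(C)OC)[C@H](COCc2ccccc2)Oc2c(OC)cc(C3(COCc4ccccc4)OCCO3)cc2OC)ccc1OCc1ccccc1 | intermediate
19 | (S)-3-(benzyloxy)-1-[4-(benzyloxy)-3-methoxyphenyl]-2-(4-{2-[(benzyloxy)methyl]-1,3-dioxolan-2-yl}-2,6-dimethoxyphenoxy)propan-1-one | COc1cc(C(=O)[C@H](COCc2ccccc2)Oc2c(OC)cc(C3(COCc4ccccc4)OCCO3)cc2OC)ccc1OCc1ccccc1 | intermediate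
20 | (1R,2S)-3-(benzyloxy)-1-[4-(benzyloxy)-3-methoxyphenyl]-2-(4-{2-[(benzyloxy)methyl]-1,3-dioxolan-2-yl}-2,6-dimethoxyphenoxy)propan-1-ol | COc1cc([C@@H](O)[C@H](COCc2ccccc2)Oc2c(OC)cc(C3(COCc4ccccc4)OCCO3)cc2OC)ccc1OCc1ccccc1 | intermediate
21 | (1R,2S)-1-(4-hydroxy-3-methoxyphenyl)-2-{4-[2-(hydroxymethyl)-1,3-dioxolan-2-yl]-2,6-dimethoxyphenoxy}propane-1,3-diol | COc1cc([C@@H](O)[C@H](CO)Oc2c(OC)cc(C3(CO)OCCO3)cc2OC)ccc1O | intermediate
22 | 2-hydroxy-1-(4-{[(1R,2S)-1,3-dihydroxy-1-(4-hydroxy-3-methoxyphenyl)propan-2-yl]oxy}-3,5-dimethoxyphenyl)ethan-1-one | COc1cc([C@@H](O)[C@H](CO)Oc2c(OC)cc(C(=O)CO)cc2OC)ccc1O | target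

**Step count**

Total: 14 steps. Longest linear sequence: 13 steps (steps 1–9 and 11–14, from acetosyringone); step 10 is a one-step side branch.

**Steps most likely to fail**

1. Step 12 (reduction at C7). A six-membered zinc chelate through the C9 benzyloxy oxygen may compete with the five-membered chelate through the aryloxy oxygen and erode the erythro preference; slow enolisation at C8 of the ketone is a second hazard. Fallback, with C7 set by SN2 inversion instead of chelation: starting from ketone 19, reduction with the bulky non-chelating hydride LiBH(s-Bu)3 (THF, −78 °C) should follow the polar Felkin–Anh model and give mainly the threo alcohol (1S,2S)-3-(benzyloxy)-1-[4-(benzyloxy)-3-methoxyphenyl]-2-(ArB-oxy)propan-1-ol F1. Mitsunobu esterification of this alcohol (4-nitrobenzoic acid, PPh3, DIAD, toluene, 0 °C → rt) should invert C7 to the (1R,2S) 4-nitrobenzoate F2, and methanolysis (K2CO3, MeOH, rt) rejoins the route at alcohol 20.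

2. Step 8 (key alkylation). The glycolate enolate may fragment (loss of the auxiliary anion) before it is alkylated, the hard chloromethyl ether may alkylate on oxygen, or facial selectivity may be eroded by the bulky ring B aryloxy group. Fallback, which forms the C8–O bond with inversion from the chiral pool: commercial O-benzyl-D-serine is deaminated with retention (NaNO2, aq H2SO4, 0 °C) to (R)-3-(benzyloxy)-2-hydroxypropanoic acid F3 and esterified (MeOH, cat. H2SO4) to methyl (R)-3-(benzyloxy)-2-hydroxypropanoate F4. Starting from phenol 6, Mitsunobu etherification with this ester (PPh3, DIAD, THF, 0 °C → rt) should give methyl (S)-3-(benzyloxy)-2-(ArB-oxy)propanoate F5, and aminolysis (MeONHMe·HCl, i-PrMgCl, THF, −20 °C) rejoins the route at Weinreb amide 14.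

3. Step 11 (acylation of the ring A Grignard reagent). The basic arylmagnesium reagent may deprotonate C8, leading to epimerisation or β-elimination of benzyloxide, and the preceding aminolysis of the hindered imide may be sluggish. Fallback under base-free conditions: starting from imide 13, LiSEt (EtSH, n-BuLi, THF, 0 °C) should displace the auxiliary to give S-ethyl (S)-3-(benzyloxy)-2-(ArB-oxy)propanethioate F6. Liebeskind–Srogl coupling of this thioester with commercial 4-(benzyloxy)-3-methoxyphenylboronic acid (Pd2(dba)3, P(2-furyl)3, copper thiophene-2-carboxylate CuO2CC4H3S, THF, 50 °C) rejoins the route at ketone 19.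

**Further compounds**

F1 | step 12 | (1S,2S)-3-(benzyloxy)-1-[4-(benzyloxy)-3-methoxyphenyl]-2-(4-{2-[(benzyloxy)methyl]-1,3-dioxolan-2-yl}-2,6-dimethoxyphenoxy)propan-1-ol | COc1cc([C@H](O)[C@H](COCc2ccccc2)Oc2c(OC)cc(C3(COCc4ccccc4)OCCO3)cc2OC)ccc1OCc1ccccc1
F2 | step 12 | (1R,2S)-3-(benzyloxy)-1-[4-(benzyloxy)-3-methoxyphenyl]-2-(4-{2-[(benzyloxy)methyl]-1,3-dioxolan-2-yl}-2,6-dimethoxyphenoxy)propyl 4-nitrobenzoate | COc1cc([C@@H](OC(=O)c2ccc(cc2)[N+](=O)[O-])[C@H](COCc2ccccc2)Oc2c(OC)cc(C3(COCc4ccccc4)OCCO3)cc2OC)ccc1OCc1ccccc1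
F3 | step 8 | (R)-3-(benzyloxy)-2-hydroxypropanoic acid | O[C@H](COCc1ccccc1)C(=O)O
F4 | step 8 | methyl (R)-3-(benzyloxy)-2-hydroxypropanoate | O[C@H](COCc1ccccc1)C(=O)OC
F5 | step 8 | methyl (S)-3-(benzyloxy)-2-(4-{2-[(benzyloxy)methyl]-1,3-dioxolan-2-yl}-2,6-dimethoxyphenoxy)propanoate | COC(=O)[C@H](COCc1ccccc1)Oc1c(OC)cc(C2(COCc3ccccc3)OCCO2)cc1OC
F6 | step 11 | S-ethyl (S)-3-(benzyloxy)-2-(4-{2-[(benzyloxy)methyl]-1,3-dioxolan-2-yl}-2,6-dimethoxyphenoxy)propanethioate | CCSC(=O)[C@H](COCc1ccccc1)Oc1c(OC)cc(C2(COCc3ccccc3)OCCO2)cc1OC
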